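The ten-membered carbocycle C1–C10 is cut across C2–C3. C1=C10 (the later oxirane) and C4=C5 are 1,5-related through that bond, so the ring is the [3,3] product of a C5–C10 cyclohexane bearing vinyl and hydroxyl on C10 and an (E)-alkoxypropenyl group on C5. One anionic oxy-Cope step expands six to ten, sets Z-C4=C5 and the C3 stereocentre, and gives a regiodefined C1 enolate that is oxidised in the same flask. The precursor is a cyclohexanol with the oxygens on C6, C8, C10 and the C7 side chain on one face, made from a lipase-desymmetrised cyclohexenediol by Claisen rearrangement, iodolactonisation and radical alkynylation.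

Key step: step 17

Remark 1: locants C1–C15 are those of the target (oxirane C1/C10, acetate C3, C4=C5, lactone oxygen on C6, methacrylate on C8, C11–C13 lactone carbons, C14 on C10, C15 on C4) and are used for every intermediate.
Remark 2: the oxirane of the target is cis (C2 and C9 on the same side), so it is taken from a 1(10)Z alkene; displacement at C1 of the chelation-derived cis-diol would give the trans-oxirane and is avoided.
Remark 3: an unassisted vinyl Grignard or vinylcerium reagent is expected to enter C10 equatorially and give the trans-dialkenyl carbinol (E-C4=C5 after rearrangement), so axial delivery is enforced with MAD.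
Remark 4 (assumption): the lipase is taken to hydrolyse the acetate on the future C8; with an enzyme of opposite preference the same monoacetate 3 results from lipase monoacetylation of the meso diol.

Step 1
Reactants: 1 cyclohexa-1,3-diene
Product: 2 cis-cyclohex-2-ene-1,4-diyl diacetate (meso)
Conditions: Pd(OAc)2 (cat.), LiCl (cat.), LiOAc, p-benzoquinone, AcOH, 25 °C
Reagents that add atoms: acetic acid (as lithium acetate), CC(=O)O
Why: Pd-catalysed oxidative 1,4-diacetoxylation of a conjugated diene, in which the π-allylpalladium intermediate is opened by external acetate on the face away from the metal when a little chloride blocks inner-sphere delivery, so the two acetates on the future C5 and C8 are cis.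

Step 2
Reactants: 2 cis-cyclohex-2-ene-1,4-diyl diacetate
Product: 3 (1S,4R)-4-hydroxycyclohex-2-en-1-yl acetate
Conditions: Candida antarctica lipase B, phosphate buffer pH 7, 25 °C
Reagents that add atoms: none
Why: Lipase desymmetrisation of a meso diacetate by hydrolysis of one enantiotopic ester, which fixes the absolute configuration of the whole route (future C8 R) and distinguishes the future O8 from the oxygen that drives the Claisen step.

Step 3
Reactants: 3 (1S,4R)-4-hydroxycyclohex-2-en-1-yl acetate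
Product: 4 (1S,4R)-4-[(tert-butyldiphenylsilyl)oxy]cyclohex-2-en-1-yl acetate
Conditions: TBDPSCl, imidazole, DMF, 25 °C
Reagents that add atoms: tert-butyl(chloro)diphenylsilane, CC(C)(C)[Si](Cl)(c1ccccc1)c1ccccc1
Why: Imidazole-promoted silylation of a secondary alcohol, putting on O8 a group that survives every step up to the late desilylation.

Step 4
Reactants: 4 (1S,4R)-4-[(tert-butyldiphenylsilyl)oxy]cyclohex-2-en-1-yl acetate
Product: 5 (1S,4R)-4-[(tert-butyldiphenylsilyl)oxy]cyclohex-2-en-1-ol
Conditions: K2CO3, MeOH, 0 → 25 °C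
Reagents that add atoms: none
Why: Base-catalysed transesterification (methanolysis) of the acetate frees the allylic alcohol on the future C5 without touching the silyl ether.

Step 5
Reactants: 5 (1S,4R)-4-[(tert-butyldiphenylsilyl)oxy]cyclohex-2-en-1-ol; 6 N,N-dimethylacetamide dimethyl acetal
Product: 8 cyclohexenyl acetamide, via ketene N,O-acetal 7 (not isolated)
Conditions: 6, xylene, 140 °C
Reagents that add atoms: N,N-dimethylacetamide dimethyl acetal 6, COC(C)(OC)N(C)C
Why: Eschenmoser–Claisen rearrangement, in which alcohol exchange gives the ketene N,O-acetal whose [3,3] shift forms C7–C11 on the ring face from which the C5–O bond leaves, that is cis to the C8 silyloxy group (C7 S), and moves the double bond to C5=C6.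

Step 6
Reactants: 8 cyclohexenyl acetamide
Product: 9 enone amide (C10 ketone, C5=C6)
Conditions: Rh2(cap)4 (cap = caprolactamate, 1 mol %), aq. TBHP, ClCH2CH2Cl, 40 °C
Reagents that add atoms: tert-butyl hydroperoxide, CC(C)(C)OO
Why: Dirhodium-caprolactamate-catalysed allylic C–H oxidation of a cyclohexene to the enone with tert-butylperoxy radicals, which should take the unhindered C10 methylene in preference to the tertiary C7–H flanked by the silyloxy group.

Step 7
Reactants: 9 enone amide
Product: 10 C10 ethylene ketal (C5=C6 retained)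
Conditions: (TMSOCH2)2, TMSOTf (cat.), CH2Cl2, −78 °C
Reagents that add atoms: 1,2-bis(trimethylsilyloxy)ethane, C[Si](C)(C)OCCO[Si](C)(C)C
Why: Aprotic silyl-triflate-catalysed ketalisation with the bis-silyl ether of ethylene glycol, conditions under which an enone double bond does not migrate, masks C10 while O6 and the C5 substituent are introduced.

Step 8
Reactants: 10 C10 ethylene ketal
Product: 12 iodolactone, via iminium lactone iodide 11 (not isolated)
Conditions: I2, THF/H2O, 25 °C, dark
Reagents that add atoms: iodine, II; water, O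
Why: Iodolactonisation of a γ,δ-unsaturated N,N-dimethylamide, in which the amide oxygen opens the iodonium ion at C6 in 5-exo mode from the face of C11 (cis-fused ring, O6 cis to C11 and O8), iodide sits anti on C5, and water hydrolyses the iminium ether to the lactone.

Step 9
Reactants: 13 ethynyltrimethylsilane
Product: 15 trimethyl{[(trifluoromethyl)sulfonyl]ethynyl}silane, via lithium (trimethylsilyl)acetylide 14 (not isolated)
Conditions: n-BuLi, Et2O, −78 °C; then Tf2O, −78 °C
Reagents that add atoms: trifluoromethanesulfonic anhydride, O=S(=O)(OS(=O)(=O)C(F)(F)F)C(F)(F)F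
Why: Deprotonation of the terminal alkyne and sulfonylation of the lithium acetylide with triflic anhydride give the alkynyl triflone used as radical trap in step 10.

Step 10
Reactants: 12 iodolactone; 15 trimethyl{[(trifluoromethyl)sulfonyl]ethynyl}silane
Product: 16 5-[(trimethylsilyl)ethynyl] lactone
Conditions: 15, (Bu3Sn)2 (cat.), hν, benzene, 25 °C
Reagents that add atoms: trimethyl{[(trifluoromethyl)sulfonyl]ethynyl}silane 15, C[Si](C)(C)C#CS(=O)(=O)C(F)(F)F
Why: Radical alkynylation of a secondary alkyl iodide with an alkynyl triflone (the C5 radical adds to the sulfonyl-bearing alkyne carbon, the triflyl radical is lost and the CF3 radical carries the chain by iodine abstraction), with the radical trapped on the face opposite the C6–O bond of the cis-fused lactone so that the alkyne is trans to O6.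

Step 11
Reactants: 16 5-[(trimethylsilyl)ethynyl] lactone
Product: 18 5-ethynyl-6,12-diol, via silylalkynyl diol 17 (not isolated)
Conditions: LiAlH4, THF, 0 °C; then K2CO3, MeOH, 25 °C
Reagents that add atoms: none
Why: Hydride reduction of the lactone to the 6,12-diol, followed by base-catalysed methanolysis of the alkynyl C–Si bond, removes the acyloxy leaving group β to C10 before the ketone is unveiled.

Step 12
Reactants: 18 5-ethynyl-6,12-diol
Product: 19 5-ethynyl-6,12-bis(tert-butyldimethylsilyl) ether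
Conditions: TBSOTf, 2,6-lutidine, CH2Cl2, −78 → 0 °C
Reagents that add atoms: tert-butyldimethylsilyl trifluoromethanesulfonate, CC(C)(C)[Si](C)(C)OS(=O)(=O)C(F)(F)F
Why: Silyl triflate with a hindered pyridine base silylates the primary and the hindered secondary alcohol under conditions cold enough to spare the dioxolane.

Step 13
Reactants: 19 5-ethynyl-6,12-bis(tert-butyldimethylsilyl) ether; 20 trimethylaluminium
Product: 22 (E)-vinyl iodide ketal, via alkenylalane 21 (not isolated)
Conditions: 20, Cp2ZrCl2, CH2Cl2, 0 → 25 °C; then I2, THF, −30 °C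
Reagents that add atoms: trimethylaluminium 20, C[Al](C)C; iodine, II
Why: Zirconium-catalysed syn-carboalumination of the terminal alkyne puts methyl (C15) on C4 and aluminium on C3 trans to C5, and iodinolysis of the C–Al bond with retention gives the E-alkenyl iodide that fixes the enol-ether geometry.

Step 14
Reactants: 22 (E)-vinyl iodide ketal
Product: 23 C10 ketone
Conditions: PPTS, acetone/H2O, 40 °C
Reagents that add atoms: water, O
Why: Mild acid-catalysed hydrolysis of the dioxolane, tolerated by the vinyl iodide and silyl ethers, gives the ketone in which C5, now epimerisable, rests in the equatorial arrangement trans to O6.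

Step 15
Reactants: 23 C10 ketone; 24 vinylmagnesium bromide
Product: 25 cis-1-vinyl-2-[(E)-1-iodoprop-1-en-2-yl]cyclohexanol
Conditions: MAD (from Me3Al and 2,6-di-tert-butyl-4-methylphenol, toluene, 25 °C), −78 °C; then 24, THF, −78 °C
Reagents that add atoms: vinylmagnesium bromide 24, C=C[Mg]Br
Why: Grignard 1,2-addition to a ketone pre-complexed with the bulky aluminium Lewis acid MAD, which shields the equatorial trajectory so that vinyl enters axially on the chair holding O6 and O8 equatorial and C11 axial, setting C10 (R) with vinyl cis to the C5 alkenyl group and the hydroxyl cis to O6 and O8.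

Step 16
Reactants: 25 cis-1-vinyl-2-[(E)-1-iodoprop-1-en-2-yl]cyclohexanol; 26 (4-methoxyphenyl)methanol
Product: 27 oxy-Cope precursor (E-enol ether)
Conditions: 26, CuI (cat.), 3,4,7,8-tetramethyl-1,10-phenanthroline (cat.), Cs2CO3, toluene, 80 °C
Reagents that add atoms: (4-methoxyphenyl)methanol 26, COc1ccc(CO)cc1
Why: Copper-catalysed Ullmann-type C–O coupling of a vinyl iodide with a primary alcohol proceeds with retention of alkene geometry, and carbonate in toluene does not generate a dissociated tertiary alkoxide, so the dienol should not rearrange prematurely.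

Step 17
Reactants: 27 oxy-Cope precursor
Product: 30 (Z)-1-hydroxycyclodec-5-enone, via potassium alkoxide 28 (not isolated), via potassium enolate 29 (not isolated)
Conditions: KH, 18-crown-6, THF, 0 → 25 °C; then 2-(phenylsulfonyl)-3-phenyloxaziridine, −78 °C; aq. NH4Cl
Reagents that add atoms: 2-(phenylsulfonyl)-3-phenyloxaziridine, O=S(=O)(N1OC1c1ccccc1)c1ccccc1
Why: KH with 18-crown-6 gives the dissociated C10 alkoxide 28, whose concerted [3,3] shift (anionic oxy-Cope, the known ring expansion of 1,2-dialkenylcyclohexanols to cyclodec-5-enones) forms C2–C3 as C5–C10 breaks, so the ten-membered ring arises by ring expansion through a six-centre chair transition state and not by cyclisation of a chain. The three equatorial oxygens on C6, C8 and C10 hold the cyclohexane chair with the C10 vinyl axial and the C5 alkenyl equatorial, so on the Cope chair C9 is equatorial and C6 axial, which gives the enolate 29 with C2 and C9 trans and the required Z-C4=C5. C3 is created by suprafacial transfer from C5 across the E-enol ether, whose alkoxy group is equatorial on the Cope chair, so C3 is S. The enolate forms only toward C1 and is trapped cold by the N-sulfonyloxaziridine (enolate hydroxylation) before proton exchange can move it to C9, where the C8 silyloxy group would be eliminated. The C1 carbinol configuration (attack expected on the outer face, 1R) is of no consequence because C1 becomes sp2 in step 20.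

Step 18
Reactants: 30 (Z)-1-hydroxycyclodec-5-enone; 31 methylmagnesium bromide
Product: 32 1,10-cis-diol
Conditions: 31 (excess), THF, −78 → 0 °C
Reagents that add atoms: methylmagnesium bromide 31, C[Mg]Br
Why: Chelation-controlled Grignard addition to an α-hydroxy ketone, in which the magnesium alkoxide chelate directs methyl (C14) to the carbonyl face away from C2, gives the 1,10-cis-diol whatever the C1 configuration.

Step 19
Reactants: 32 1,10-cis-diol
Product: 33 cyclic thionocarbonate
Conditions: 1,1′-thiocarbonyldiimidazole, DMAP, toluene, 90 °C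
Reagents that add atoms: 1,1′-thiocarbonyldiimidazole, S=C(n1ccnc1)n1ccnc1
Why: Thiocarbonylation of a cis-1,2-diol to the cyclic thionocarbonate is the first stage of the Corey–Winter olefination.

Step 20
Reactants: 33 cyclic thionocarbonate
Product: 34 (1(10)Z,4Z)-diene
Conditions: 1,3-dimethyl-2-phenyl-1,3,2-diazaphospholidine, THF, 40 °C
Reagents that add atoms: none
Why: Corey–Winter fragmentation, in which the phosphorus reagent abstracts sulfur and the resulting carbene loses CO2 in a stereospecific syn-elimination, converts the cis-thionocarbonate into the 1(10)Z alkene at a temperature too low for Cope rearrangement of the 1,5-diene.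

Step 21
Reactants: 34 (1(10)Z,4Z)-diene
Product: 35 6,12-diol
Conditions: HF·pyridine, pyridine, THF, 0 °C
Reagents that add atoms: none
Why: Buffered HF·pyridine cleaves the primary and the secondary tert-butyldimethylsilyl ethers while the more acid-stable tert-butyldiphenylsilyl ether on O8 stays, so only O6 and O12 are freed.

Step 22
Reactants: 35 6,12-diol
Product: 37 cis-fused 6,12-lactone, via lactol 36 (not isolated)
Conditions: TEMPO (cat.), PhI(OAc)2, CH2Cl2, 25 °C
Reagents that add atoms: none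
Why: Oxidative lactonisation of a 1,4-diol, in which the oxoammonium species oxidises the primary alcohol, the aldehyde closes onto the cis C6 hydroxyl and the lactol is oxidised again, can give only the 6,12-lactone because O8 is still silylated.

Step 23
Reactants: 37 cis-fused 6,12-lactone; 38 N,N-dimethylmethyleneiminium iodide
Product: 42 α-methylene lactone, via lithium enolate 39 (not isolated), via Mannich base 40 (not isolated), via ammonium iodide 41 (not isolated)
Conditions: LDA, THF, −78 °C; 38, −78 → 0 °C; then MeI, MeOH, 25 °C; then aq. NaHCO3, CH2Cl2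
Reagents that add atoms: N,N-dimethylmethyleneiminium iodide 38, C=[N+](C)C.[I-]
Why: α-Methylenation of a lactone by Mannich reaction of its lithium enolate with the iminium salt, N-methylation and base-induced β-elimination of trimethylamine, after which C11 is sp2 and carries no configuration.

Step 24
Reactants: 42 α-methylene lactone
Product: 43 C8 alcohol
Conditions: TBAF, AcOH, THF, 25 °C
Reagents that add atoms: none
Why: Fluoride cleavage of the tert-butyldiphenylsilyl ether, buffered with acetic acid so that the C8 alkoxide neither adds to the methylene lactone nor translactonises.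

Step 25
Reactants: 43 C8 alcohol
Product: 44 (1R,10S)-epoxy alcohol
Conditions: VO(acac)2 (cat.), TBHP (decane), CH2Cl2, 0 °C
Reagents that add atoms: tert-butyl hydroperoxide, CC(C)(C)OO
Why: Hydroxyl-directed epoxidation of a homoallylic alcohol by a vanadium alkylperoxide delivers oxygen to C1=C10 on the face of the C8 hydroxyl, giving the (1R,10S) cis-oxirane, while C4=C5 is deactivated by two allylic oxygens and the methylene lactone is electron-poor.

Step 26
Reactants: 44 (1R,10S)-epoxy alcohol; 45 methacrylic anhydride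
Product: 46 C8 methacrylate
Conditions: 45, Et3N, DMAP, CH2Cl2, 0 °C
Reagents that add atoms: methacrylic anhydride 45, C=C(C)C(=O)OC(=O)C(C)=C
Why: DMAP-catalysed acylation of the secondary C8 alcohol with the anhydride under non-acidic conditions leaves the oxirane intact.

Step 27
Reactants: 46 C8 methacrylate
Product: 47 C3 alcohol
Conditions: DDQ, CH2Cl2/pH 7 buffer, 0 °C
Reagents that add atoms: none
Why: Oxidative cleavage of the 4-methoxybenzyl ether by DDQ (benzylic hydride abstraction, then hydrolysis of the oxocarbenium ion) runs under buffered conditions tolerated by the oxirane and both acrylate units.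

Step 28
Reactants: 47 C3 alcohol; 48 acetic anhydride
Product: 49 target CNP0267696.1
Conditions: 48, pyridine, DMAP (cat.), CH2Cl2, 0 °C
Reagents that add atoms: acetic anhydride 48, CC(=O)OC(C)=O
Why: DMAP-catalysed acetylation of the allylic C3 alcohol completes the target without touching any stereocentre.

Compound list
1 | cyclohexa-1,3-diene | C1=CC=CCC1 | starting material
2 | cis-cyclohex-2-ene-1,4-diyl diacetate (meso; carbinol carbons are the future C5 and C8) | CC(=O)O[C@@H]1CC[C@H](OC(C)=O)C=C1 | intermediate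
3 | (1S,4R)-4-hydroxycyclohex-2-en-1-yl acetate (free OH on the future C8, acetate on the future C5) | O[C@@H]1CC[C@H](OC(C)=O)C=C1 | intermediate
4 | (1S,4R)-4-[(tert-butyldiphenylsilyl)oxy]cyclohex-2-en-1-yl acetate | CC(C)(C)[Si](c2ccccc2)(c3ccccc3)O[C@@H]1CC[C@H](OC(C)=O)C=C1 | intermediate
5 | (1S,4R)-4-[(tert-butyldiphenylsilyl)oxy]cyclohex-2-en-1-ol | CC(C)(C)[Si](c2ccccc2)(c3ccccc3)O[C@@H]1CC[C@H](O)C=C1 | intermediate
6 | N,N-dimethylacetamide dimethyl acetal (1,1-dimethoxy-N,N-dimethylethanamine) | COC(C)(OC)N(C)C | starting material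
7 | ketene N,O-acetal: O-[1-(dimethylamino)vinyl] ether of 5 (not isolated) | CC(C)(C)[Si](c2ccccc2)(c3ccccc3)O[C@@H]1CC[C@H](OC(=C)N(C)C)C=C1 | intermediate
8 | 2-[(1S,6R)-6-[(tert-butyldiphenylsilyl)oxy]cyclohex-2-en-1-yl]-N,N-dimethylacetamide (C11 on C7 cis to 8-OTBDPS; C5=C6) | CC(C)(C)[Si](c2ccccc2)(c3ccccc3)O[C@@H]1CCC=C[C@@H]1CC(=O)N(C)C | intermediate
9 | 2-[(1S,6R)-6-[(tert-butyldiphenylsilyl)oxy]-4-oxocyclohex-2-en-1-yl]-N,N-dimethylacetamide (C10 ketone, C5=C6) | CC(C)(C)[Si](c2ccccc2)(c3ccccc3)O[C@@H]1CC(=O)C=C[C@@H]1CC(=O)N(C)C | intermediate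
10 | C10 ethylene ketal of 9 (spiro-1,3-dioxolane on C10, C5=C6 unchanged) | CC(C)(C)[Si](c2ccccc2)(c3ccccc3)O[C@@H]1CC6(OCCO6)C=C[C@@H]1CC(=O)N(C)C | intermediate
11 | iminium lactone iodide: 5-iodo (trans to O6), cis-fused O6–C12(=N+Me2) ring, C10 ketal (not isolated) | CC(C)(C)[Si](c2ccccc2)(c3ccccc3)O[C@@H]1CC6(OCCO6)[C@@H](I)[C@H](OC(=[N+](C)C)C5)[C@@H]15.[I-] | intermediate
12 | iodolactone: cis-fused 6,12-γ-lactone (O6 cis to C11 and to 8-OTBDPS), 5-iodo trans to O6, C10 ethylene ketal | CC(C)(C)[Si](c2ccccc2)(c3ccccc3)O[C@@H]1CC6(OCCO6)[C@@H](I)[C@H](OC(=O)C5)[C@@H]15 | intermediate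
13 | ethynyltrimethylsilane | C#C[Si](C)(C)C | starting material
14 | lithium (trimethylsilyl)acetylide (not isolated) | [Li+].[C-]#C[Si](C)(C)C | intermediate
15 | trimethyl{[(trifluoromethyl)sulfonyl]ethynyl}silane | C[Si](C)(C)C#CS(=O)(=O)C(F)(F)F | intermediate
16 | 5-[(trimethylsilyl)ethynyl] lactone (alkyne trans to O6; otherwise as 12) | CC(C)(C)[Si](c2ccccc2)(c3ccccc3)O[C@@H]1CC6(OCCO6)[C@@H](C#C[Si](C)(C)C)[C@H](OC(=O)C5)[C@@H]15 | intermediate
17 | 5-[(trimethylsilyl)ethynyl]-6,12-diol, C10 ketal, 8-OTBDPS (not isolated) | CC(C)(C)[Si](c2ccccc2)(c3ccccc3)O[C@@H]1CC6(OCCO6)[C@@H](C#C[Si](C)(C)C)[C@H](O)[C@@H]1CCO | intermediate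
18 | 5-ethynyl-6,12-diol, C10 ketal, 8-OTBDPS | CC(C)(C)[Si](c2ccccc2)(c3ccccc3)O[C@@H]1CC6(OCCO6)[C@@H](C#C)[C@H](O)[C@@H]1CCO | intermediate
19 | 5-ethynyl-6,12-bis(tert-butyldimethylsilyl) ether, C10 ketal, 8-OTBDPS | CC(C)(C)[Si](c2ccccc2)(c3ccccc3)O[C@@H]1CC6(OCCO6)[C@@H](C#C)[C@H](O[Si](C)(C)C(C)(C)C)[C@@H]1CCO[Si](C)(C)C(C)(C)C | intermediate
20 | trimethylaluminium | C[Al](C)C | starting material
21 | (E)-alkenyl(dimethyl)alane: C5–C(CH3)=CH–AlMe2 derivative of 19 (not isolated) | CC(C)(C)[Si](c2ccccc2)(c3ccccc3)O[C@@H]1CC6(OCCO6)[C@@H](/C(C)=C/[Al](C)C)[C@H](O[Si](C)(C)C(C)(C)C)[C@@H]1CCO[Si](C)(C)C(C)(C)C | intermediate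
22 | 5-[(E)-1-iodoprop-1-en-2-yl] C10 ketal with 6-OTBS, 7-(2-TBSO-ethyl), 8-OTBDPS | CC(C)(C)[Si](c2ccccc2)(c3ccccc3)O[C@@H]1CC6(OCCO6)[C@@H](/C(C)=C/I)[C@H](O[Si](C)(C)C(C)(C)C)[C@@H]1CCO[Si](C)(C)C(C)(C)C | intermediate
23 | C10 ketone: 5-[(E)-1-iodoprop-1-en-2-yl] trans to 6-OTBS; O6, C11 and O8 all cis | CC(C)(C)[Si](c2ccccc2)(c3ccccc3)O[C@@H]1CC(=O)[C@@H](/C(C)=C/I)[C@H](O[Si](C)(C)C(C)(C)C)[C@@H]1CCO[Si](C)(C)C(C)(C)C | intermediate
24 | vinylmagnesium bromide | C=C[Mg]Br | starting material
25 | (5S,6R,7R,8R,10R)-cis-1-vinyl-2-[(E)-1-iodoprop-1-en-2-yl]cyclohexanol: 10-OH cis to O6 and O8, vinyl cis to the C5 alkenyl group | CC(C)(C)[Si](c2ccccc2)(c3ccccc3)O[C@@H]1C[C@@](O)(C=C)[C@@H](/C(C)=C/I)[C@H](O[Si](C)(C)C(C)(C)C)[C@@H]1CCO[Si](C)(C)C(C)(C)C | intermediate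
26 | (4-methoxyphenyl)methanol | COc1ccc(CO)cc1 | starting material
27 | oxy-Cope precursor: (5S,6R,7R,8R,10R)-cis-1-vinyl-2-[(E)-1-(4-methoxybenzyloxy)prop-1-en-2-yl]cyclohexanol with 6-OTBS, 7-(2-TBSO-ethyl), 8-OTBDPS; O6, C11, O8 and O10 all cis | CC(C)(C)[Si](c2ccccc2)(c3ccccc3)O[C@@H]1C[C@@](O)(C=C)[C@@H](/C(C)=C/OCc4ccc(OC)cc4)[C@H](O[Si](C)(C)C(C)(C)C)[C@@H]1CCO[Si](C)(C)C(C)(C)C | intermediate
28 | potassium C10 alkoxide of 27 (not isolated) | CC(C)(C)[Si](c2ccccc2)(c3ccccc3)O[C@@H]1C[C@@]([O-])(C=C)[C@@H](/C(C)=C/OCc4ccc(OC)cc4)[C@H](O[Si](C)(C)C(C)(C)C)[C@@H]1CCO[Si](C)(C)C(C)(C)C.[K+] | intermediate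
29 | potassium enolate of the (Z)-cyclodec-5-enone: C1=C10–O− with C2 and C9 trans, Z-C4=C5, (3S)-OPMB, 6-OTBS, 7-(2-TBSO-ethyl), 8-OTBDPS (not isolated) | CC(C)(C)[Si](c2ccccc2)(c3ccccc3)O[C@@H]1C/C([O-])=C/C[C@H](OCc4ccc(OC)cc4)/C(C)=C\[C@H](O[Si](C)(C)C(C)(C)C)[C@@H]1CCO[Si](C)(C)C(C)(C)C.[K+] | intermediate
30 | (1R,3S,4Z,6S,7R,8R)-1-hydroxy-(Z)-cyclodec-5-enone (C10 ketone) with 3-OPMB, 6-OTBS, 7-(2-TBSO-ethyl), 8-OTBDPS | CC(C)(C)[Si](c2ccccc2)(c3ccccc3)O[C@@H]1CC(=O)[C@H](O)C[C@H](OCc4ccc(OC)cc4)/C(C)=C\[C@H](O[Si](C)(C)C(C)(C)C)[C@@H]1CCO[Si](C)(C)C(C)(C)C | intermediate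
31 | methylmagnesium bromide | C[Mg]Br | starting material
32 | (1R,10S)-1,10-cis-diol with C14 methyl on C10 | CC(C)(C)[Si](c2ccccc2)(c3ccccc3)O[C@@H]1C[C@@](O)(C)[C@H](O)C[C@H](OCc4ccc(OC)cc4)/C(C)=C\[C@H](O[Si](C)(C)C(C)(C)C)[C@@H]1CCO[Si](C)(C)C(C)(C)C | intermediate
33 | 1,10-cyclic thionocarbonate of 32 | CC(C)(C)[Si](c2ccccc2)(c3ccccc3)O[C@@H]1C[C@]6(C)OC(=S)O[C@@H]6C[C@H](OCc4ccc(OC)cc4)/C(C)=C\[C@H](O[Si](C)(C)C(C)(C)C)[C@@H]1CCO[Si](C)(C)C(C)(C)C | intermediate
34 | (1(10)Z,4Z)-4,10-dimethylcyclodeca-1(10),4-diene with 3-OPMB, 6-OTBS, 7-(2-TBSO-ethyl), 8-OTBDPS | CC(C)(C)[Si](c2ccccc2)(c3ccccc3)O[C@@H]1C/C(C)=C\C[C@H](OCc4ccc(OC)cc4)/C(C)=C\[C@H](O[Si](C)(C)C(C)(C)C)[C@@H]1CCO[Si](C)(C)C(C)(C)C | intermediate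
35 | 6,12-diol of 34 (8-OTBDPS and 3-OPMB retained) | CC(C)(C)[Si](c2ccccc2)(c3ccccc3)O[C@@H]1C/C(C)=C\C[C@H](OCc4ccc(OC)cc4)/C(C)=C\[C@H](O)[C@@H]1CCO | intermediate
36 | 6,12-lactol, mixture of C12 anomers (not isolated) | CC(C)(C)[Si](c2ccccc2)(c3ccccc3)O[C@@H]1C/C(C)=C\C[C@H](OCc4ccc(OC)cc4)/C(C)=C\[C@H](OC(O)C5)[C@@H]15 | intermediate
37 | cis-fused 6,12-γ-lactone with 3-OPMB, 8-OTBDPS, (1(10)Z,4Z)-diene | CC(C)(C)[Si](c2ccccc2)(c3ccccc3)O[C@@H]1C/C(C)=C\C[C@H](OCc4ccc(OC)cc4)/C(C)=C\[C@H](OC(=O)C5)[C@@H]15 | intermediate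
38 | N,N-dimethylmethyleneiminium iodide | C=[N+](C)C.[I-] | starting material
39 | lithium enolate of lactone 37 (not isolated) | CC(C)(C)[Si](c2ccccc2)(c3ccccc3)O[C@@H]1C/C(C)=C\C[C@H](OCc4ccc(OC)cc4)/C(C)=C\[C@H](OC([O-])=C5)[C@@H]15.[Li+] | intermediate
40 | 11-(dimethylaminomethyl) lactone, C11 epimers (not isolated) | CC(C)(C)[Si](c2ccccc2)(c3ccccc3)O[C@@H]1C/C(C)=C\C[C@H](OCc4ccc(OC)cc4)/C(C)=C\[C@H](OC(=O)C5CN(C)C)[C@@H]15 | intermediate
41 | 11-(trimethylammoniomethyl) lactone iodide (not isolated) | CC(C)(C)[Si](c2ccccc2)(c3ccccc3)O[C@@H]1C/C(C)=C\C[C@H](OCc4ccc(OC)cc4)/C(C)=C\[C@H](OC(=O)C5C[N+](C)(C)C)[C@@H]15.[I-] | intermediate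
42 | α-methylene-γ-lactone (C11=C13) with 3-OPMB, 8-OTBDPS, (1(10)Z,4Z)-diene | CC(C)(C)[Si](c2ccccc2)(c3ccccc3)O[C@@H]1C/C(C)=C\C[C@H](OCc4ccc(OC)cc4)/C(C)=C\[C@H](OC(=O)C5=C)[C@@H]15 | intermediate
43 | 8-hydroxy α-methylene lactone with 3-OPMB, (1(10)Z,4Z)-diene | O[C@@H]1C/C(C)=C\C[C@H](OCc4ccc(OC)cc4)/C(C)=C\[C@H](OC(=O)C5=C)[C@@H]15 | intermediate
44 | (1R,10S)-1,10-epoxy-8-hydroxy lactone with 3-OPMB (oxirane cis to 8-OH) | O[C@@H]1C[C@]6(C)O[C@@H]6C[C@H](OCc4ccc(OC)cc4)/C(C)=C\[C@H](OC(=O)C5=C)[C@@H]15 | intermediate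
45 | methacrylic anhydride | C=C(C)C(=O)OC(=O)C(C)=C | starting material
46 | 8-methacrylate of 44 (3-OPMB) | C=C(C)C(=O)O[C@@H]1C[C@]6(C)O[C@@H]6C[C@H](OCc4ccc(OC)cc4)/C(C)=C\[C@H](OC(=O)C5=C)[C@@H]15 | intermediate
47 | 3-hydroxy 8-methacrylate epoxy lactone | C=C(C)C(=O)O[C@@H]1C[C@]6(C)O[C@@H]6C[C@H](O)/C(C)=C\[C@H](OC(=O)C5=C)[C@@H]15 | intermediate
48 | acetic anhydride | CC(=O)OC(C)=O | starting material
49 | CNP0267696.1: (1R,3S,4Z,6S,7R,8R,10S)-3-acetoxy-1,10-epoxy-8-(methacryloyloxy)germacra-4,11(13)-dien-12,6-olide | C=C(C)C(=O)O[C@@H]1C[C@]2(C)O[C@@H]2C[C@H](OC(C)=O)/C(C)=C\[C@@H]2OC(=O)C(=C)[C@@H]21 | target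

Total step count: 28 (27 on the main line plus step 9, the preparation of the alkynyl triflone).
Longest linear sequence: 27 steps (1–8 and 10–28) from cyclohexa-1,3-diene.

Steps most likely to fail

Step 17 (key step). The alkoxide may leak through a boat or through the ring-flipped chair, which would erode the Z geometry and the C3 configuration; a silyl group may migrate from O6 to the C10 alkoxide; or the enolate may exchange protons before oxygen transfer and lose its regiochemistry. Fallback: starting from 27, the tertiary alcohol is silylated with N-(trimethylsilyl)imidazole to give the C10 trimethylsilyl ether F3, which is heated in o-dichlorobenzene at about 200 °C in base-washed glass for the neutral siloxy-Cope rearrangement through the same chair; this gives the regiodefined trimethylsilyl enol ether F4. Rubottom oxidation with dimethyldioxirane (acetone, −40 °C) should give the 1-(trimethylsilyloxy) ketone F5, and citric acid in methanol releases 30, where the route resumes.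

Step 15. The vinyl group may be delivered equatorially instead of axially (poor facial selectivity), or the hindered ketone may be enolised by the Grignard reagent. Fallback: starting from 23, lithium (trimethylsilyl)acetylide in THF at −78 °C is used, because small sp-hybridised nucleophiles add axially to cyclohexanones; it should give the silylethynyl carbinol F1. K2CO3 in methanol removes silicon to give the ethynyl carbinol F2, and semi-hydrogenation (H2, Pd on CaCO3 poisoned with Pb(OAc)2, quinoline) returns to 25.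

Step 25. Oxygen may be delivered to the wrong face of C1=C10, or the free C8 hydroxyl may open the new oxirane to a transannular ether. Fallback: starting from 43, the alcohol is acylated first (45, Et3N, DMAP) to give the diene methacrylate F6, which is epoxidised under reagent control by Shi epoxidation (fructose-derived ketone of the enantiomeric series matched to the β-face, KHSO5, K2CO3 buffer, MeCN/dimethoxymethane/H2O, 0 °C); the product is 46.

Further compounds
F1 | step 15 | silylethynyl carbinol: 10-[(trimethylsilyl)ethynyl] analogue of 25, alkyne axial and cis to the C5 alkenyl group | CC(C)(C)[Si](c2ccccc2)(c3ccccc3)O[C@@H]1C[C@@](O)(C#C[Si](C)(C)C)[C@@H](/C(C)=C/I)[C@H](O[Si](C)(C)C(C)(C)C)[C@@H]1CCO[Si](C)(C)C(C)(C)C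
F2 | step 15 | ethynyl carbinol: 10-ethynyl analogue of 25 | CC(C)(C)[Si](c2ccccc2)(c3ccccc3)O[C@@H]1C[C@@](O)(C#C)[C@@H](/C(C)=C/I)[C@H](O[Si](C)(C)C(C)(C)C)[C@@H]1CCO[Si](C)(C)C(C)(C)C
F3 | step 17 | C10 trimethylsilyl ether of 27 | CC(C)(C)[Si](c2ccccc2)(c3ccccc3)O[C@@H]1C[C@@](O[Si](C)(C)C)(C=C)[C@@H](/C(C)=C/OCc4ccc(OC)cc4)[C@H](O[Si](C)(C)C(C)(C)C)[C@@H]1CCO[Si](C)(C)C(C)(C)C
F4 | step 17 | trimethylsilyl enol ether of the (Z)-cyclodec-5-enone (C1=C10–OTMS, C2 and C9 trans) | CC(C)(C)[Si](c2ccccc2)(c3ccccc3)O[C@@H]1C/C(O[Si](C)(C)C)=C/C[C@H](OCc4ccc(OC)cc4)/C(C)=C\[C@H](O[Si](C)(C)C(C)(C)C)[C@@H]1CCO[Si](C)(C)C(C)(C)C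
F5 | step 17 | 1-(trimethylsilyloxy) ketone: O1-trimethylsilyl ether of 30 | CC(C)(C)[Si](c2ccccc2)(c3ccccc3)O[C@@H]1CC(=O)[C@H](O[Si](C)(C)C)C[C@H](OCc4ccc(OC)cc4)/C(C)=C\[C@H](O[Si](C)(C)C(C)(C)C)[C@@H]1CCO[Si](C)(C)C(C)(C)C
F6 | step 25 | diene methacrylate: 8-methacrylate of 43 | C=C(C)C(=O)O[C@@H]1C/C(C)=C\C[C@H](OCc4ccc(OC)cc4)/C(C)=C\[C@H](OC(=O)C5=C)[C@@H]15
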